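## Retrosynthetic overview
1. The cyclohexene is the cis (endo, "ortho") [4+2] homodimer of one achiral monomer, 7-hydroxy-8-methoxy-3-[(E)-3-methylbuta-1,3-dienyl]coumarin. The cuts are ring bonds C5–C6 and C1–C2.
2. Forward, the 7-O-TIPS monomer is dimerised by a hole-catalysed (radical-cation) Diels–Alder reaction inside a chiral ion pair. C5–C6 forms first (tail to tail), and C1–C2 closure then sets both stereocentres at once. Fluoride in the same flask frees the phenols.
3. The monomer's pyranone ring and complete C5 diene come in one operation from a salicylaldehyde and a C7 dienoic acid (deconjugative O-acylation, intramolecular Knoevenagel).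
4. The salicylaldehyde comes from 2-methoxyresorcinol (formylation, 4-O-silylation), and the acid from prenal and malonic acid.
5. Ring order: the two pyranone rings first (monomer stage), the cyclohexene last, as proposed for the biogenesis.

Assumption: the sense of induction of the chiral anion in step 5 cannot be predicted, so the antipode that gives the (1R,2R) series is fixed by one test run (both derive from commercial BINOL antipodes).

## Route

**Step 1**
Reactants: 1 2-methoxyresorcinol
Product: 3 2,4-dihydroxy-3-methoxybenzaldehyde, via iminium chloride 2 (not isolated)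
Conditions: POCl3 (1.2 equiv), DMF (1.5 equiv), MeCN, −15 → 25 °C; then H2O, 50 °C
Reagents that add atoms: N,N-dimethylformamide CN(C)C=O; water O
Why: Vilsmeier–Haack formylation; C4 and C6 are equivalent by symmetry and are the only positions ortho to one OH and para to the other, so one regioisomer forms and hydrolysis of the iminium salt gives the aldehyde (no stereocentre).

**Step 2**
Reactants: 3 2,4-dihydroxy-3-methoxybenzaldehyde
Product: 4 2-hydroxy-3-methoxy-4-[(triisopropylsilyl)oxy]benzaldehyde
Conditions: TIPSCl (1.05 equiv), imidazole (2.0 equiv), CH2Cl2, 0 °C → rt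
Reagents that add atoms: chlorotriisopropylsilane CC(C)[Si](Cl)(C(C)C)C(C)C
Why: Chemoselective O-silylation; the 2-OH is hydrogen-bonded to the formyl group and flanked on both sides, so the bulky silyl chloride reacts only at the more acidic, more open 4-OH.

**Step 3**
Reactants: 5 3-methylbut-2-enal (prenal); 6 malonic acid
Product: 8 (2E)-5-methylhexa-2,4-dienoic acid, via alkylidenemalonic acid 7 (not isolated)
Conditions: pyridine, piperidine (10 mol%), 90 °C
Reagents that add atoms: none
Why: Knoevenagel–Doebner condensation; decarboxylation of the alkylidenemalonic acid in pyridine gives the (2E)-acid under thermodynamic control.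

**Step 4**
Reactants: 8 (2E)-5-methylhexa-2,4-dienoic acid; 4 2-hydroxy-3-methoxy-4-[(triisopropylsilyl)oxy]benzaldehyde
Product: 12 8-methoxy-3-[(1E)-3-methylbuta-1,3-dien-1-yl]-7-[(triisopropylsilyl)oxy]-2H-chromen-2-one, via acid chloride 9 (not isolated), via dienylketene 10 (not isolated), via aryl dienoate 11 (not isolated)
Conditions: (COCl)2 (1.2 equiv), DMF (cat.), CH2Cl2, 0 °C → rt, evaporate; then 4, Et3N (3 equiv), 4 Å MS, BHT (1 mol%), CH2Cl2, 0 → 40 °C; DBU (20 mol%) to finish
Reagents that add atoms: none
Why: Deconjugative acylation followed by intramolecular Knoevenagel (aldol) condensation; Et3N removes HCl from the acid chloride in a 1,6 sense (as with sorbyl chloride), the phenol traps the dienylketene as the 3,5-dienoate, and its doubly activated CH2 condenses with the ortho formyl group, while the E alkene follows from the s-trans dienoyl conformer and from conjugation, and staying at or below 40 °C avoids thermal (racemic) dimerisation.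

**Step 5**
Reactants: 12 8-methoxy-3-[(1E)-3-methylbuta-1,3-dien-1-yl]-7-[(triisopropylsilyl)oxy]-2H-chromen-2-one (two molecules)
Product: 14 CNP0264408.1 = 7-hydroxy-3-{(E)-2-[(1R,2R)-2-(7-hydroxy-8-methoxy-2-oxo-2H-chromen-3-yl)-1,4-dimethylcyclohex-3-en-1-yl]ethenyl}-8-methoxy-2H-chromen-2-one, via bis-TIPS dimer 13 (not isolated)
Conditions: [9-mesityl-2,7-dimethoxythioxanthylium][IDPi] (2.5 mol%; IDPi = enantiopure N,N'-bis(trifluoromethylsulfonyl)imidodiphosphorimidate anion built from two 3,3'-diaryl-BINOL units), 2,6-di-tert-butylpyridine (5 mol%), CH2Cl2/toluene 1:1 (0.2 M), −78 °C, green LED 525 nm, argon; then TBAF (2.4 equiv), AcOH (2.6 equiv), THF, 0 °C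
Reagents that add atoms: none
Why: Proposed new method: green light (not absorbed by 12) excites the thioxanthylium dye, which oxidises one molecule of 12 (oxidation potential estimated well below that of the excited dye) to a radical cation that stays paired with the confined chiral anion in the non-polar medium, bonds tail to tail (C4'–C4') to the s-cis diene of a neutral 12 and closes C1'–C3' in the endo sense (coumarinyl cis to alkenyl), so that both stereocentres (1R,2R) arise in one enantio-determining event, after which the less easily oxidised adduct radical cation takes an electron from fresh 12 (chain) and any cyclobutane formed reversibly drains to the cyclohexene; the closest known reaction types are the thioxanthylium-photocatalysed radical-cation Diels–Alder reaction and the IDPi-paired, counteranion-directed radical-cation [2+2] cycloaddition of styrenes, and buffered fluoride then cleaves both aryl silyl ethers without touching lactones, alkenes or the non-acidic stereocentres.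

## Compound list
1 | 2-methoxybenzene-1,3-diol (2-methoxyresorcinol) | COc1c(O)cccc1O | starting material
2 | N-(2,4-dihydroxy-3-methoxybenzylidene)-N-methylmethanaminium chloride | C[N+](C)=Cc1ccc(O)c(OC)c1O.[Cl-] | intermediate
3 | 2,4-dihydroxy-3-methoxybenzaldehyde | O=Cc1ccc(O)c(OC)c1O | intermediate
4 | 2-hydroxy-3-methoxy-4-[(triisopropylsilyl)oxy]benzaldehyde | O=Cc1ccc(O[Si](C(C)C)(C(C)C)C(C)C)c(OC)c1O | intermediate
5 | 3-methylbut-2-enal (prenal) | CC(C)=CC=O | starting material
6 | malonic acid | OC(=O)CC(=O)O | starting material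
7 | 2-(3-methylbut-2-en-1-ylidene)propanedioic acid | CC(C)=CC=C(C(=O)O)C(=O)O | intermediate
8 | (2E)-5-methylhexa-2,4-dienoic acid | CC(C)=C/C=C/C(=O)O | intermediate
9 | (2E)-5-methylhexa-2,4-dienoyl chloride | CC(C)=C/C=C/C(=O)Cl | intermediate
10 | (3E)-5-methylhexa-1,3,5-trien-1-one (dienylketene) | C=C(C)/C=C/C=C=O | intermediate
11 | 2-formyl-6-methoxy-5-[(triisopropylsilyl)oxy]phenyl (3E)-5-methylhexa-3,5-dienoate | C=C(C)/C=C/CC(=O)Oc1c(C=O)ccc(O[Si](C(C)C)(C(C)C)C(C)C)c1OC | intermediate
12 | 8-methoxy-3-[(1E)-3-methylbuta-1,3-dien-1-yl]-7-[(triisopropylsilyl)oxy]-2H-chromen-2-one | C=C(C)/C=C/c1cc2ccc(O[Si](C(C)C)(C(C)C)C(C)C)c(OC)c2oc1=O | intermediate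
13 | bis(7-O-triisopropylsilyl) ether of the target, (1R,2R), coumarinyl cis to alkenyl | COc1c(O[Si](C(C)C)(C(C)C)C(C)C)ccc2cc(/C=C/[C@@]3(C)CCC(C)=C[C@H]3c3cc4ccc(O[Si](C(C)C)(C(C)C)C(C)C)c(OC)c4oc3=O)c(=O)oc12 | intermediate
14 | CNP0264408.1, 7-hydroxy-3-{(E)-2-[(1R,2R)-2-(7-hydroxy-8-methoxy-2-oxo-2H-chromen-3-yl)-1,4-dimethylcyclohex-3-en-1-yl]ethenyl}-8-methoxy-2H-chromen-2-one | COc1c(O)ccc2cc(/C=C/[C@@]3(C)CCC(C)=C[C@H]3c3cc4ccc(O)c(OC)c4oc3=O)c(=O)oc12 | target

## Step count and risks
Total step count: 5. Longest linear sequence: 4 (1 → 3 → 4 → 12 → 14).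

**Step 5 is the most exposed.**
- Risk: the ee, the cis/trans ratio and the [4+2]/[2+2] partition of an ion-pair-controlled radical-cation dimerisation are untested on this substrate. The 3-vinylcoumarin diene (C4=C3–C1'=C2') or acid-triggered oligomerisation could also compete.
- Fallback: it sets out from 12 and replaces asymmetric catalysis with a purely thermal pericyclic dimerisation followed by resolution.
- Heating 12 in toluene (2 M, BHT, sealed tube, 110 °C) gives the cis adduct as a racemate, that is 13 together with its mirror image, the (1S,2S) bis-silyl ether F1.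
- After chromatographic removal of minor isomers, preparative chiral SFC on an amylose tris(3,5-dimethylphenylcarbamate) phase separates the two.
- The route is rejoined at 13, which goes into the TBAF/AcOH stage of step 5.

**Step 4 is second.**
- Risk: the dienylketene may dimerise, acylation may stop at a conjugated ester that resists epsilon-deprotonation, or the product may oligomerise.
- Fallback: it sets out from 4 and attaches the C5 unit to a preformed coumarin by cross-coupling.
- Wittig olefination with ethyl (triphenylphosphoranylidene)acetate in hot N,N-diethylaniline gives the ethyl o-hydroxycinnamate F2.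
- This cinnamate lactonises in the same solution to 8-methoxy-7-[(triisopropylsilyl)oxy]coumarin F3.
- Bromination (Br2, NaOAc, AcOH) gives the 3-bromocoumarin F4.
- Heck coupling with 2-methylbut-3-en-2-ol (Pd(OAc)2, P(o-tol)3, Et3N, DMF, 90 °C) gives the tertiary allylic alcohol F5.
- Dehydration with catalytic PPTS in toluene (80 °C, BHT) rejoins the route at 12.

**Step 1 is third.**
- Risk: the free diol can give aryl formates, double formylation or low recovery.
- Fallback: it sets out from 1 and reverses the order of events, which also removes the selectivity question of step 2.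
- Monosilylation of excess 1 (TIPSCl, imidazole) gives 2-methoxy-3-[(triisopropylsilyl)oxy]phenol F6.
- Its single free OH directs a magnesium-phenoxide ortho-formylation (MgCl2, Et3N, paraformaldehyde, MeCN, reflux) to the only open ortho carbon.
- The route is rejoined at 4.

## Further compounds
F1 | step 5 | (1S,2S) enantiomer of 13 | COc1c(O[Si](C(C)C)(C(C)C)C(C)C)ccc2cc(/C=C/[C@]3(C)CCC(C)=C[C@@H]3c3cc4ccc(O[Si](C(C)C)(C(C)C)C(C)C)c(OC)c4oc3=O)c(=O)oc12
F2 | step 4 | ethyl (2E)-3-{2-hydroxy-3-methoxy-4-[(triisopropylsilyl)oxy]phenyl}prop-2-enoate | CCOC(=O)/C=C/c1ccc(O[Si](C(C)C)(C(C)C)C(C)C)c(OC)c1O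
F3 | step 4 | 8-methoxy-7-[(triisopropylsilyl)oxy]-2H-chromen-2-one | COc1c(O[Si](C(C)C)(C(C)C)C(C)C)ccc2ccc(=O)oc12
F4 | step 4 | 3-bromo-8-methoxy-7-[(triisopropylsilyl)oxy]-2H-chromen-2-one | COc1c(O[Si](C(C)C)(C(C)C)C(C)C)ccc2cc(Br)c(=O)oc12
F5 | step 4 | 3-[(1E)-3-hydroxy-3-methylbut-1-en-1-yl]-8-methoxy-7-[(triisopropylsilyl)oxy]-2H-chromen-2-one | COc1c(O[Si](C(C)C)(C(C)C)C(C)C)ccc2cc(/C=C/C(C)(C)O)c(=O)oc12
F6 | step 1 | 2-methoxy-3-[(triisopropylsilyl)oxy]phenol | COc1c(O)cccc1O[Si](C(C)C)(C(C)C)C(C)C
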